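The 42-membered lactone ring (C1–C41 plus the ring oxygen) is opened at a cis-disubstituted alkene, C38=C39, which lies in an unbranched stretch between the C32–C37 hexamethylene chain and C40. Ring-closing alkyne metathesis of a diyne forms the C38≡C39 bond and the macrocycle in one operation; semihydrogenation then sets the Z geometry. The precursor is the open-chain C41 ester of the (2Z,4Z)-dienoic acid whose two chain ends are methyl-capped alkynes, with all twelve hydroxyl groups as TBS ethers. Its dienoate is made by a Z-selective Horner–Wadsworth–Emmons union, so no free dienoic acid is handled.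

Key step: step 37

Remark: C-numbers are those of the target (C1 lactone carbonyl, C41 the ring carbon bearing the lactone oxygen, C42–C50 side chain); TBS = tert-butyldimethylsilyl, TBSO = its oxygen-bound form.
Assumption: (S)-2-(2-bromoethyl)oxirane, prop-1-ynyllithium and 2-[bis(2,2,2-trifluoroethoxy)phosphoryl]acetic acid are taken as purchased (the first is also the epoxide recovered from hydrolytic kinetic resolution of the racemate).

**C3–C15 aldehyde enoate**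

Step 1
Reactants: 1 propane-1,3-diol; 2 allyl acetate
Product: 3 (4R,6R)-nona-1,8-diene-4,6-diol
Conditions: [Ir(cod)Cl]2 (5 mol%), (R)-Cl,MeO-BIPHEP (10 mol%), 4-chloro-3-nitrobenzoic acid (20 mol%), Cs2CO3 (40 mol%), allyl acetate (10 equiv), 1,4-dioxane, 90 °C
Reagents that add atoms: allyl acetate (second equivalent of 2), CC(=O)OCC=C
Why: Krische two-directional transfer-hydrogenative allylation from the alcohol oxidation level, in which each of the two transient aldehydes takes one allyl group from one molecule of 2 under ligand control (the ligand enantiomer is the one expected to deliver the R,R-diol), sets C9 and C11 as the C2-symmetric anti-diol.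

Step 2
Reactants: 3 (4R,6R)-nona-1,8-diene-4,6-diol
Product: 4 (4R,6R)-4,6-bis(TBSO)nona-1,8-diene
Conditions: TBSCl, imidazole, DMF, rt
Reagents that add atoms: tert-butyldimethylsilyl chloride, CC(C)(C)[Si](C)(C)Cl
Why: Imidazole-promoted silyl ether formation masks both secondary alcohols before the oxidative cleavage.

Step 3
Reactants: 4 (4R,6R)-4,6-bis(TBSO)nona-1,8-diene
Product: 6 (3R,5R)-3,5-bis(TBSO)heptane-1,7-diol, via dialdehyde 5 (not isolated)
Conditions: O3, CH2Cl2/MeOH, −78 °C; then NaBH4, −78 °C → rt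
Reagents that add atoms: ozone, [O-][O+]=O
Why: Ozonolysis of both terminal alkenes with reductive work-up gives the primary diol without touching the silyl ethers or the stereocentres.

Step 4
Reactants: 6 (3R,5R)-3,5-bis(TBSO)heptane-1,7-diol; 2 allyl acetate
Product: 7 (4S,6R,8R,10S)-6,8-bis(TBSO)trideca-1,12-diene-4,10-diol
Conditions: [Ir(cod)Cl]2 (5 mol%), (S)-Cl,MeO-BIPHEP (10 mol%), 4-chloro-3-nitrobenzoic acid (20 mol%), Cs2CO3 (40 mol%), allyl acetate (10 equiv), 1,4-dioxane, 90 °C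
Reagents that add atoms: allyl acetate (second equivalent of 2), CC(=O)OCC=C
Why: A second two-directional Krische allylation, again consuming one molecule of 2 at each terminus but now with the ligand of opposite handedness, should set C7 and C13 anti to C9 and C11 by catalyst control over the β-silyloxy centres.

Step 5
Reactants: 7 (4S,6R,8R,10S)-6,8-bis(TBSO)trideca-1,12-diene-4,10-diol
Product: 8 (4S,6R,8R,10S)-4,6,8,10-tetrakis(TBSO)trideca-1,12-diene
Conditions: TBSOTf, 2,6-lutidine, CH2Cl2, −78 → 0 °C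
Reagents that add atoms: tert-butyldimethylsilyl triflate, CC(C)(C)[Si](C)(C)OS(=O)(=O)C(F)(F)F
Why: Triflate-mediated silylation protects the two new carbinols, giving the all-anti tetrakis(silyl ether).

Step 6
Reactants: 8 (4S,6R,8R,10S)-4,6,8,10-tetrakis(TBSO)trideca-1,12-diene
Product: 9 (3R,5S,7S,9R)-3,5,7,9-tetrakis(TBSO)undecanedial
Conditions: O3, CH2Cl2, −78 °C; then PPh3, −78 °C → rt
Reagents that add atoms: ozone, [O-][O+]=O
Why: Ozonolysis with reductive (phosphine) work-up gives the C2-symmetric dialdehyde whose formyl carbons are C5 and C15.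

Step 7
Reactants: 9 (3R,5S,7S,9R)-3,5,7,9-tetrakis(TBSO)undecanedial; 10 ethyl 2-[bis(2,2,2-trifluoroethoxy)phosphoryl]propanoate
Product: 11 ethyl (2Z,5S,7R,9S,11R)-5,7,9,11-tetrakis(TBSO)-2-methyl-13-oxotridec-2-enoate (C3–C15 aldehyde enoate)
Conditions: 10 (0.5 equiv), KN(SiMe3)2, 18-crown-6, THF, −78 °C; unreacted 9 recovered and recycled
Reagents that add atoms: none
Why: A Still–Gennari olefination run with a deficit of phosphonate converts one of the two homotopic formyl groups, so the mono-adduct is a single compound, and the trifluoroethyl phosphonate under dissociating conditions should give the Z-trisubstituted C4=C5 enoate.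

**C16–C38 methyl ketone**

Step 8
Reactants: 12 1-bromo-5-chloropentane; 13 prop-1-ynyllithium
Product: 14 8-chlorooct-2-yne
Conditions: THF/DMPU, −78 °C → rt
Reagents that add atoms: none
Why: SN2 alkylation of the acetylide takes place at the bromide terminus and leaves the chloride for Grignard formation.

Step 9
Reactants: 14 8-chlorooct-2-yne; 15 (S)-2-(2-bromoethyl)oxirane
Product: 17 (R)-1-bromododec-10-yn-3-ol, via Grignard reagent 16 (not isolated)
Conditions: Mg, BrCH2CH2Br (cat.), THF, reflux; then 15, CuI (10 mol%), THF, −40 → −20 °C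
Reagents that add atoms: none
Why: CuI-catalysed Grignard opening of the terminal epoxide at its CH2 (C32) is faster than coupling at the C–Br bond at low temperature, and C31 comes unchanged from epoxide 15.

Step 10
Reactants: 17 (R)-1-bromododec-10-yn-3-ol
Product: 18 (R)-1-bromo-3-(TBSO)dodec-10-yne
Conditions: TBSOTf, 2,6-lutidine, CH2Cl2, −78 °C
Reagents that add atoms: tert-butyldimethylsilyl triflate, CC(C)(C)[Si](C)(C)OS(=O)(=O)C(F)(F)F
Why: Non-nucleophilic silylation protects the carbinol without displacing the primary bromide.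

Step 11
Reactants: 18 (R)-1-bromo-3-(TBSO)dodec-10-yne; 15 (S)-2-(2-bromoethyl)oxirane
Product: 20 (3R,7R)-1-bromo-7-(TBSO)hexadec-14-yn-3-ol, via Grignard reagent 19 (not isolated)
Conditions: Mg, THF, 40 °C; then 15, CuI (10 mol%), THF, −40 → −20 °C
Reagents that add atoms: none
Why: The γ-silyloxy Grignard reagent has no β-leaving group and opens the epoxide at CH2 (C28) under CuI catalysis, so C27 is again taken from 15.

Step 12
Reactants: 20 (3R,7R)-1-bromo-7-(TBSO)hexadec-14-yn-3-ol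
Product: 21 (3R,7R)-1-bromo-3,7-bis(TBSO)hexadec-14-yne
Conditions: TBSOTf, 2,6-lutidine, CH2Cl2, −78 °C
Reagents that add atoms: tert-butyldimethylsilyl triflate, CC(C)(C)[Si](C)(C)OS(=O)(=O)C(F)(F)F
Why: Silyl ether formation as in step 10.

Step 13
Reactants: 21 (3R,7R)-1-bromo-3,7-bis(TBSO)hexadec-14-yne; 15 (S)-2-(2-bromoethyl)oxirane
Product: 23 (3R,7S,11R)-1-bromo-7,11-bis(TBSO)icos-18-yn-3-ol, via Grignard reagent 22 (not isolated)
Conditions: Mg, THF, 40 °C; then 15, CuI (10 mol%), THF, −40 → −20 °C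
Reagents that add atoms: none
Why: A third CuI-catalysed Grignard epoxide opening adds C21–C24 and brings in C23 from 15, the 7S descriptor of 23 reflecting only a change of CIP priorities caused by the free C3 hydroxyl and not a change of configuration.

Step 14
Reactants: 23 (3R,7S,11R)-1-bromo-7,11-bis(TBSO)icos-18-yn-3-ol
Product: 24 (3R,7R,11R)-1-bromo-3,7,11-tris(TBSO)icos-18-yne
Conditions: TBSOTf, 2,6-lutidine, CH2Cl2, −78 °C
Reagents that add atoms: tert-butyldimethylsilyl triflate, CC(C)(C)[Si](C)(C)OS(=O)(=O)C(F)(F)F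
Why: Silyl ether formation as in step 10.

Step 15
Reactants: 24 (3R,7R,11R)-1-bromo-3,7,11-tris(TBSO)icos-18-yne
Product: 25 [(3R,7R,11R)-3,7,11-tris(TBSO)icos-18-ynyl]triphenylphosphonium bromide
Conditions: PPh3, i-Pr2NEt (cat.), MeCN, 80 °C
Reagents that add atoms: triphenylphosphine, c1ccc(cc1)P(c1ccccc1)c1ccccc1
Why: SN2 quaternisation of the phosphine by the primary bromide (C21) gives the Wittig salt.

Step 16
Reactants: 25 [(3R,7R,11R)-3,7,11-tris(TBSO)icos-18-ynyl]triphenylphosphonium bromide; 26 1,1-dimethoxypropan-2-one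
Product: 28 (2Z,5R,9R,13R)-2-methyl-5,9,13-tris(TBSO)docos-2-en-20-ynal (C19–C38 enal), via dimethyl acetal 27 (not isolated)
Conditions: NaN(SiMe3)2, THF, −78 °C; 26, −78 °C → rt; then aq. oxalic acid, THF, 0 °C
Reagents that add atoms: water, O
Why: Wittig olefination of the non-stabilised ylide with an α,α-dialkoxy ketone should place the acetal carbon cis to the chain (Z-trisubstituted C20=C21), and mild acid hydrolysis of the allylic acetal then frees the enal without loss of silyl ethers.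

Step 17
Reactants: 28 (2Z,5R,9R,13R)-2-methyl-5,9,13-tris(TBSO)docos-2-en-20-ynal; 29 (S)-4-benzyl-3-propionyloxazolidin-2-one
Product: 30 (S)-4-benzyl-3-[(2S,3S,4Z,7R,11R,15R)-3-hydroxy-2,4-dimethyl-7,11,15-tris(TBSO)tetracos-4-en-22-ynoyl]oxazolidin-2-one
Conditions: 29, Bu2BOTf, Et3N, CH2Cl2, −78 → 0 °C; 28, −78 → 0 °C; pH 7 buffer, MeOH, H2O2
Reagents that add atoms: none
Why: Evans syn aldol reaction, in which the Z-boron enolate adds through a Zimmerman–Traxler transition state on the face fixed by the auxiliary, sets C18 and C19 (syn).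

Step 18
Reactants: 30 Evans aldol adduct
Product: 31 (2S,3S,4Z,7R,11R,15R)-3-hydroxy-N-methoxy-N,2,4-trimethyl-7,11,15-tris(TBSO)tetracos-4-en-22-ynamide
Conditions: MeNH(OMe)·HCl, Me3Al, CH2Cl2, −20 → 0 °C
Reagents that add atoms: N,O-dimethylhydroxylamine hydrochloride, CNOC.Cl
Why: Me3Al-mediated transamination (Weinreb amide formation), assisted by the free β-hydroxyl, removes the auxiliary without epimerising C18.

Step 19
Reactants: 31 Weinreb amide
Product: 32 (2S,3S,4Z,7R,11R,15R)-N-methoxy-N,2,4-trimethyl-3,7,11,15-tetrakis(TBSO)tetracos-4-en-22-ynamide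
Conditions: TBSOTf, 2,6-lutidine, CH2Cl2, −78 → 0 °C
Reagents that add atoms: tert-butyldimethylsilyl triflate, CC(C)(C)[Si](C)(C)OS(=O)(=O)C(F)(F)F
Why: Silylation of the allylic C19 hydroxyl before the organometallic step.

Step 20
Reactants: 32 silylated Weinreb amide
Product: 33 (3S,4S,5Z,8R,12R,16R)-3,5-dimethyl-4,8,12,16-tetrakis(TBSO)pentacos-5-en-23-yn-2-one (C16–C38 methyl ketone)
Conditions: MeMgBr, THF, 0 °C
Reagents that add atoms: methylmagnesium bromide, C[Mg]Br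
Why: Weinreb ketone synthesis, in which the chelated tetrahedral intermediate stops the addition at the methyl ketone (the methyl is C16).

**C39–C50 phosphonate**

Step 21
Reactants: 34 (R)-propylene oxide; 35 6-bromohex-1-ene
Product: 37 (R)-non-8-en-2-ol, via Grignard reagent 36 (not isolated)
Conditions: Mg, THF; then 34, CuI (10 mol%), THF, −30 → 0 °C
Reagents that add atoms: none
Why: CuI-catalysed Grignard opening of the epoxide at CH2 leaves the chiral-pool centre C49 untouched.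

Step 22
Reactants: 37 (R)-non-8-en-2-ol
Product: 38 (R)-tert-butyldimethyl(non-8-en-2-yloxy)silane
Conditions: TBSCl, imidazole, DMF, rt
Reagents that add atoms: tert-butyldimethylsilyl chloride, CC(C)(C)[Si](C)(C)Cl
Why: Standard silyl ether formation.

Step 23
Reactants: 38 (R)-tert-butyldimethyl(non-8-en-2-yloxy)silane
Product: 39 (R)-7-(TBSO)octanal
Conditions: O3, CH2Cl2, −78 °C; then PPh3
Reagents that add atoms: ozone, [O-][O+]=O
Why: Ozonolysis of the terminal alkene gives the C43 aldehyde.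

Step 24
Reactants: 39 (R)-7-(TBSO)octanal
Product: 40 (3R,4R,10R)-10-(TBSO)-3-methylundec-1-en-4-ol
Conditions: (Z)-but-2-ene, KOtBu, n-BuLi, THF, −78 → −45 °C; (−)-Ipc2BOMe, −78 °C; BF3·OEt2; 39, −78 °C; then NaOH, H2O2
Reagents that add atoms: (Z)-but-2-ene, C/C=C\C
Why: Brown crotylboration, in which the (Z)-crotylborane reacts through a chair transition state to give the syn adduct and the isopinocampheyl groups choose the aldehyde face, sets C42 and C43.

Step 25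
Reactants: 40 (3R,4R,10R)-10-(TBSO)-3-methylundec-1-en-4-ol
Product: 41 tert-butyl (3R,4R,10R)-10-(TBSO)-3-methylundec-1-en-4-yl carbonate
Conditions: NaN(SiMe3)2, Boc2O, THF, −78 → 0 °C
Reagents that add atoms: di-tert-butyl dicarbonate, CC(C)(C)OC(=O)OC(=O)OC(C)(C)C
Why: Acylation of the alkoxide installs the internal carbonate nucleophile for the cyclisation.

Step 26
Reactants: 41 homoallylic tert-butyl carbonate
Product: 42 (4R,5S,6R)-4-(iodomethyl)-5-methyl-6-[(6R)-6-(TBSO)heptyl]-1,3-dioxan-2-one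
Conditions: IBr, toluene, −85 °C
Reagents that add atoms: iodine monobromide, IBr
Why: Bartlett–Smith iodocarbonate cyclisation, in which the carbonate carbonyl attacks the iodonium ion through a chair-like six-membered transition state with both chain substituents equatorial, should give the 1,3-syn relationship and so set C41.

Step 27
Reactants: 42 iodo carbonate
Product: 43 (2S,3R,9R)-9-(TBSO)-2-[(2R)-oxiran-2-yl]decan-3-ol
Conditions: K2CO3, MeOH, rt
Reagents that add atoms: none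
Why: Carbonate methanolysis frees the C41 alkoxide, which displaces iodide in an intramolecular Williamson reaction to give the terminal epoxide with C41 unchanged.

Step 28
Reactants: 43 epoxy alcohol
Product: 44 (R)-2-[(2R,3R,9R)-3,9-bis(TBSO)decan-2-yl]oxirane
Conditions: TBSOTf, 2,6-lutidine, CH2Cl2, −78 °C
Reagents that add atoms: tert-butyldimethylsilyl triflate, CC(C)(C)[Si](C)(C)OS(=O)(=O)C(F)(F)F
Why: Buffered low-temperature silylation protects the C43 hydroxyl and spares the epoxide.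

Step 29
Reactants: 44 silylated epoxide; 13 prop-1-ynyllithium
Product: 45 (5S,6R,7R,13R)-7,13-bis(TBSO)-6-methyltetradec-2-yn-5-ol (C39–C50 alcohol)
Conditions: 13, BF3·OEt2, THF, −78 °C
Reagents that add atoms: none
Why: Yamaguchi–Hirao alkynylation opens the BF3-activated terminal epoxide at C40 only, which gives the but-2-ynyl carbinol free of allenyl isomers and leaves the C41 hydroxyl free.

Step 30
Reactants: 45 C39–C50 alcohol; 46 2-[bis(2,2,2-trifluoroethoxy)phosphoryl]acetic acid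
Product: 47 (5S,6R,7R,13R)-7,13-bis(TBSO)-6-methyltetradec-2-yn-5-yl 2-[bis(2,2,2-trifluoroethoxy)phosphoryl]acetate
Conditions: DCC, DMAP (cat.), CH2Cl2, 0 °C → rt
Reagents that add atoms: none
Why: Steglich esterification of the hindered secondary alcohol with the activated phosphonoacetic acid puts the future C1–C2 unit on O41.

**Union and endgame**

Step 31
Reactants: 33 C16–C38 methyl ketone; 11 C3–C15 aldehyde enoate
Product: 48 C3–C38 aldol adduct (ethyl Z-enoate with 15-hydroxy, 17-oxo and eight TBSO groups; configuration as in the SMILES)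
Conditions: 33, c-Hex2BCl, Et3N, Et2O, −78 → 0 °C; 11, −78 → −20 °C; pH 7 buffer, MeOH, H2O2
Reagents that add atoms: none
Why: Paterson boron aldol reaction, with kinetic enolisation on the methyl side and addition through a cyclic transition state in which the α-methyl centre C18 of the enol borinate should direct the attack (1,4-syn induction), sets C15.

Step 32
Reactants: 48 C3–C38 aldol adduct
Product: 49 C3–C38 15,17-anti-diol
Conditions: Me4NBH(OAc)3, MeCN/AcOH, −30 °C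
Reagents that add atoms: none
Why: Evans–Saksena reduction, in which the acetoxyborohydride bound to the C15 hydroxyl delivers hydride intramolecularly, should give the 1,3-anti diol and so set C17 (anti to C18, which completes the C17–C19 triad).

Step 33
Reactants: 49 C3–C38 15,17-anti-diol
Product: 50 C3–C38 ethyl enoate with ten TBSO groups
Conditions: TBSOTf, 2,6-lutidine, CH2Cl2, −78 → 0 °C
Reagents that add atoms: tert-butyldimethylsilyl triflate, CC(C)(C)[Si](C)(C)OS(=O)(=O)C(F)(F)F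
Why: Silylation of both new carbinols gives a uniform protecting-group set for a single final deprotection.

Step 34
Reactants: 50 C3–C38 ethyl enoate
Product: 51 C3–C38 Z-allylic alcohol
Conditions: i-Bu2AlH, CH2Cl2, −78 °C
Reagents that add atoms: none
Why: 1,2-Reduction of the enoate by i-Bu2AlH gives the allylic alcohol with the C4=C5 geometry retained.

Step 35
Reactants: 51 C3–C38 Z-allylic alcohol
Product: 52 C3–C38 Z-enal
Conditions: Dess–Martin periodinane, NaHCO3, CH2Cl2, 0 °C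
Reagents that add atoms: none
Why: Buffered hypervalent-iodine oxidation should give the Z-enal without isomerisation.

Step 36
Reactants: 52 C3–C38 Z-enal; 47 C39–C50 phosphonoacetate
Product: 53 seco ester diyne (C41 ester of the (2Z,4Z)-dienoic acid, both alkynes methyl-capped, twelve TBSO groups)
Conditions: 47, KN(SiMe3)2, 18-crown-6, THF, −78 °C; then 52, −78 °C
Reagents that add atoms: none
Why: Still–Gennari (Z-selective Horner–Wadsworth–Emmons) olefination joins the two fragments and builds the C2=C3 Z-alkene of the ester in one step.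

Step 37
Reactants: 53 seco ester diyne
Product: 54 42-membered cycloalkyne lactone (C38≡C39, twelve TBSO groups)
Conditions: Mo(≡C-C6H4-4-OMe)(OSiPh3)3 (20 mol%), 5 Å molecular sieves, toluene (1 mM), rt → 60 °C
Reagents that add atoms: none
Why: Each C≡C–CH3 terminus undergoes [2+2] cycloaddition with the Mo≡C unit and cycloreversion through a metallacyclobutadiene, so the first exchange loads the chain onto molybdenum with loss of but-2-yne (trapped by the sieves) and the second, intramolecular exchange forms C38≡C39. The closest known reaction type is ring-closing alkyne metathesis of methyl-capped diynes in macrolide synthesis with catalysts of the type Mo(≡CAr)(OSiPh3)3. The 42-membered ring closes end to end, by union of the two chain termini, as a strain-free cycloalkyne under high dilution and thermodynamic control, since the exchange is reversible and but-2-yne is removed. No stereocentre is formed, and the Z geometry of C38=C39 is fixed only afterwards by syn delivery of hydrogen in step 38. The step needs alkyne-over-alkene chemoselectivity, which the alkylidyne supplies (the four C=C bonds, the dienoate ester and the silyl ethers are inert to it). It also needs ring-over-oligomer selectivity, which dilution, reversibility and the unbranched CH2 surroundings of both alkynes (C37 and C40) secure.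

Step 38
Reactants: 54 cycloalkyne lactone
Product: 55 per-TBS macrolactone with Z-C38=C39
Conditions: H2 (1 atm), Pd/CaCO3 poisoned with Pb(OAc)2, quinoline, EtOAc, rt
Reagents that add atoms: none
Why: Semihydrogenation over the Pb(OAc)2-poisoned Pd/CaCO3 surface (Lindlar reduction) delivers both hydrogens to one face of the cycloalkyne, giving the Z-alkene and sparing the trisubstituted and conjugated alkenes.

Step 39
Reactants: 55 per-TBS macrolactone
Product: 56 target CNP0392687.2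
Conditions: HF·pyridine, pyridine, THF, 0 °C → rt
Reagents that add atoms: none
Why: Buffered fluoride cleavage of all twelve Si–O bonds frees the polyol under conditions mild enough for the (2Z,4Z)-dienoate and the allylic C19 alcohol.

**Compound list**

1 | propane-1,3-diol | OCCCO | starting material
2 | allyl acetate | CC(=O)OCC=C | starting material
3 | (4R,6R)-nona-1,8-diene-4,6-diol | C=CC[C@@H](O)C[C@H](O)CC=C | intermediate
4 | (4R,6R)-4,6-bis(TBSO)nona-1,8-diene | C=CC[C@@H](O[Si](C)(C)C(C)(C)C)C[C@H](O[Si](C)(C)C(C)(C)C)CC=C | intermediate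
5 | (3S,5S)-3,5-bis(TBSO)heptanedial (not isolated) | O=CC[C@@H](O[Si](C)(C)C(C)(C)C)C[C@H](O[Si](C)(C)C(C)(C)C)CC=O | intermediate
6 | (3R,5R)-3,5-bis(TBSO)heptane-1,7-diol | OCC[C@@H](O[Si](C)(C)C(C)(C)C)C[C@H](O[Si](C)(C)C(C)(C)C)CCO | intermediate
7 | (4S,6R,8R,10S)-6,8-bis(TBSO)trideca-1,12-diene-4,10-diol | C=CC[C@H](O)C[C@@H](O[Si](C)(C)C(C)(C)C)C[C@H](O[Si](C)(C)C(C)(C)C)C[C@@H](O)CC=C | intermediate
8 | (4S,6R,8R,10S)-4,6,8,10-tetrakis(TBSO)trideca-1,12-diene | C=CC[C@H](O[Si](C)(C)C(C)(C)C)C[C@@H](O[Si](C)(C)C(C)(C)C)C[C@H](O[Si](C)(C)C(C)(C)C)C[C@@H](O[Si](C)(C)C(C)(C)C)CC=C | intermediate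
9 | (3R,5S,7S,9R)-3,5,7,9-tetrakis(TBSO)undecanedial | O=CC[C@H](O[Si](C)(C)C(C)(C)C)C[C@@H](O[Si](C)(C)C(C)(C)C)C[C@H](O[Si](C)(C)C(C)(C)C)C[C@@H](O[Si](C)(C)C(C)(C)C)CC=O | intermediate
10 | ethyl 2-[bis(2,2,2-trifluoroethoxy)phosphoryl]propanoate | CCOC(=O)C(C)P(=O)(OCC(F)(F)F)OCC(F)(F)F | starting material
11 | ethyl (2Z,5S,7R,9S,11R)-5,7,9,11-tetrakis(TBSO)-2-methyl-13-oxotridec-2-enoate | CCOC(=O)/C(C)=C\C[C@H](O[Si](C)(C)C(C)(C)C)C[C@@H](O[Si](C)(C)C(C)(C)C)C[C@H](O[Si](C)(C)C(C)(C)C)C[C@@H](O[Si](C)(C)C(C)(C)C)CC=O | intermediate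
12 | 1-bromo-5-chloropentane | ClCCCCCBr | starting material
13 | prop-1-ynyllithium | [Li]C#CC | starting material
14 | 8-chlorooct-2-yne | CC#CCCCCCCl | intermediate
15 | (S)-2-(2-bromoethyl)oxirane | BrCC[C@H]1CO1 | starting material
16 | oct-6-ynylmagnesium chloride (not isolated) | CC#CCCCCC[Mg]Cl | intermediate
17 | (R)-1-bromododec-10-yn-3-ol | CC#CCCCCCC[C@@H](O)CCBr | intermediate
18 | (R)-1-bromo-3-(TBSO)dodec-10-yne | CC#CCCCCCC[C@@H](O[Si](C)(C)C(C)(C)C)CCBr | intermediate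
19 | [(R)-3-(TBSO)dodec-10-ynyl]magnesium bromide (not isolated) | CC#CCCCCCC[C@@H](O[Si](C)(C)C(C)(C)C)CC[Mg]Br | intermediate
20 | (3R,7R)-1-bromo-7-(TBSO)hexadec-14-yn-3-ol | CC#CCCCCCC[C@@H](O[Si](C)(C)C(C)(C)C)CCC[C@@H](O)CCBr | intermediate
21 | (3R,7R)-1-bromo-3,7-bis(TBSO)hexadec-14-yne | CC#CCCCCCC[C@@H](O[Si](C)(C)C(C)(C)C)CCC[C@@H](O[Si](C)(C)C(C)(C)C)CCBr | intermediate
22 | [(3R,7R)-3,7-bis(TBSO)hexadec-14-ynyl]magnesium bromide (not isolated) | CC#CCCCCCC[C@@H](O[Si](C)(C)C(C)(C)C)CCC[C@@H](O[Si](C)(C)C(C)(C)C)CC[Mg]Br | intermediate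
23 | (3R,7S,11R)-1-bromo-7,11-bis(TBSO)icos-18-yn-3-ol | CC#CCCCCCC[C@@H](O[Si](C)(C)C(C)(C)C)CCC[C@@H](O[Si](C)(C)C(C)(C)C)CCC[C@@H](O)CCBr | intermediate
24 | (3R,7R,11R)-1-bromo-3,7,11-tris(TBSO)icos-18-yne | CC#CCCCCCC[C@@H](O[Si](C)(C)C(C)(C)C)CCC[C@@H](O[Si](C)(C)C(C)(C)C)CCC[C@@H](O[Si](C)(C)C(C)(C)C)CCBr | intermediate
25 | [(3R,7R,11R)-3,7,11-tris(TBSO)icos-18-ynyl]triphenylphosphonium bromide | CC#CCCCCCC[C@@H](O[Si](C)(C)C(C)(C)C)CCC[C@@H](O[Si](C)(C)C(C)(C)C)CCC[C@@H](O[Si](C)(C)C(C)(C)C)CC[P+](c1ccccc1)(c1ccccc1)c1ccccc1.[Br-] | intermediate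
26 | 1,1-dimethoxypropan-2-one | CC(=O)C(OC)OC | starting material
27 | (2Z,5R,9R,13R)-1,1-dimethoxy-2-methyl-5,9,13-tris(TBSO)docos-2-en-20-yne (not isolated) | COC(OC)/C(C)=C\C[C@H](O[Si](C)(C)C(C)(C)C)CCC[C@H](O[Si](C)(C)C(C)(C)C)CCC[C@H](O[Si](C)(C)C(C)(C)C)CCCCCCC#CC | intermediate
28 | (2Z,5R,9R,13R)-2-methyl-5,9,13-tris(TBSO)docos-2-en-20-ynal | O=C/C(C)=C\C[C@H](O[Si](C)(C)C(C)(C)C)CCC[C@H](O[Si](C)(C)C(C)(C)C)CCC[C@H](O[Si](C)(C)C(C)(C)C)CCCCCCC#CC | intermediate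
29 | (S)-4-benzyl-3-propionyloxazolidin-2-one | CCC(=O)N1[C@@H](Cc2ccccc2)COC1=O | starting material
30 | (S)-4-benzyl-3-[(2S,3S,4Z,7R,11R,15R)-3-hydroxy-2,4-dimethyl-7,11,15-tris(TBSO)tetracos-4-en-22-ynoyl]oxazolidin-2-one | O=C(N1[C@@H](Cc2ccccc2)COC1=O)[C@@H](C)[C@H](O)/C(C)=C\C[C@H](O[Si](C)(C)C(C)(C)C)CCC[C@H](O[Si](C)(C)C(C)(C)C)CCC[C@H](O[Si](C)(C)C(C)(C)C)CCCCCCC#CC | intermediate
31 | (2S,3S,4Z,7R,11R,15R)-3-hydroxy-N-methoxy-N,2,4-trimethyl-7,11,15-tris(TBSO)tetracos-4-en-22-ynamide | CON(C)C(=O)[C@@H](C)[C@H](O)/C(C)=C\C[C@H](O[Si](C)(C)C(C)(C)C)CCC[C@H](O[Si](C)(C)C(C)(C)C)CCC[C@H](O[Si](C)(C)C(C)(C)C)CCCCCCC#CC | intermediate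
32 | (2S,3S,4Z,7R,11R,15R)-N-methoxy-N,2,4-trimethyl-3,7,11,15-tetrakis(TBSO)tetracos-4-en-22-ynamide | CON(C)C(=O)[C@@H](C)[C@H](O[Si](C)(C)C(C)(C)C)/C(C)=C\C[C@H](O[Si](C)(C)C(C)(C)C)CCC[C@H](O[Si](C)(C)C(C)(C)C)CCC[C@H](O[Si](C)(C)C(C)(C)C)CCCCCCC#CC | intermediate
33 | (3S,4S,5Z,8R,12R,16R)-3,5-dimethyl-4,8,12,16-tetrakis(TBSO)pentacos-5-en-23-yn-2-one | CC(=O)[C@@H](C)[C@H](O[Si](C)(C)C(C)(C)C)/C(C)=C\C[C@H](O[Si](C)(C)C(C)(C)C)CCC[C@H](O[Si](C)(C)C(C)(C)C)CCC[C@H](O[Si](C)(C)C(C)(C)C)CCCCCCC#CC | intermediate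
34 | (R)-propylene oxide | C[C@@H]1CO1 | starting material
35 | 6-bromohex-1-ene | C=CCCCCBr | starting material
36 | hex-5-enylmagnesium bromide (not isolated) | C=CCCCC[Mg]Br | intermediate
37 | (R)-non-8-en-2-ol | C[C@@H](O)CCCCCC=C | intermediate
38 | (R)-tert-butyldimethyl(non-8-en-2-yloxy)silane | C[C@@H](O[Si](C)(C)C(C)(C)C)CCCCCC=C | intermediate
39 | (R)-7-(TBSO)octanal | C[C@@H](O[Si](C)(C)C(C)(C)C)CCCCCC=O | intermediate
40 | (3R,4R,10R)-10-(TBSO)-3-methylundec-1-en-4-ol | C=C[C@@H](C)[C@H](O)CCCCC[C@@H](C)O[Si](C)(C)C(C)(C)C | intermediate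
41 | tert-butyl (3R,4R,10R)-10-(TBSO)-3-methylundec-1-en-4-yl carbonate | C=C[C@@H](C)[C@H](OC(=O)OC(C)(C)C)CCCCC[C@@H](C)O[Si](C)(C)C(C)(C)C | intermediate
42 | (4R,5S,6R)-4-(iodomethyl)-5-methyl-6-[(6R)-6-(TBSO)heptyl]-1,3-dioxan-2-one | IC[C@@H]1OC(=O)O[C@H](CCCCC[C@@H](C)O[Si](C)(C)C(C)(C)C)[C@@H]1C | intermediate
43 | (2S,3R,9R)-9-(TBSO)-2-[(2R)-oxiran-2-yl]decan-3-ol | C1O[C@@H]1[C@@H](C)[C@H](O)CCCCC[C@@H](C)O[Si](C)(C)C(C)(C)C | intermediate
44 | (R)-2-[(2R,3R,9R)-3,9-bis(TBSO)decan-2-yl]oxirane | C1O[C@@H]1[C@@H](C)[C@H](O[Si](C)(C)C(C)(C)C)CCCCC[C@@H](C)O[Si](C)(C)C(C)(C)C | intermediate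
45 | (5S,6R,7R,13R)-7,13-bis(TBSO)-6-methyltetradec-2-yn-5-ol | CC#CC[C@H](O)[C@@H](C)[C@H](O[Si](C)(C)C(C)(C)C)CCCCC[C@@H](C)O[Si](C)(C)C(C)(C)C | intermediate
46 | 2-[bis(2,2,2-trifluoroethoxy)phosphoryl]acetic acid | OC(=O)CP(=O)(OCC(F)(F)F)OCC(F)(F)F | starting material
47 | (5S,6R,7R,13R)-7,13-bis(TBSO)-6-methyltetradec-2-yn-5-yl 2-[bis(2,2,2-trifluoroethoxy)phosphoryl]acetate | CC#CC[C@@H]([C@@H](C)[C@H](O[Si](C)(C)C(C)(C)C)CCCCC[C@@H](C)O[Si](C)(C)C(C)(C)C)OC(=O)CP(=O)(OCC(F)(F)F)OCC(F)(F)F | intermediate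
48 | C3–C38 aldol adduct (ethyl Z-enoate; 15-OH, 17-oxo; TBSO at C7, C9, C11, C13, C19, C23, C27, C31) | CCOC(=O)/C(C)=C\C[C@H](O[Si](C)(C)C(C)(C)C)C[C@@H](O[Si](C)(C)C(C)(C)C)C[C@H](O[Si](C)(C)C(C)(C)C)C[C@@H](O[Si](C)(C)C(C)(C)C)C[C@H](O)CC(=O)[C@@H](C)[C@H](O[Si](C)(C)C(C)(C)C)/C(C)=C\C[C@H](O[Si](C)(C)C(C)(C)C)CCC[C@H](O[Si](C)(C)C(C)(C)C)CCC[C@H](O[Si](C)(C)C(C)(C)C)CCCCCCC#CC | intermediate
49 | C3–C38 15,17-anti-diol (ethyl Z-enoate; eight TBSO groups) | CCOC(=O)/C(C)=C\C[C@H](O[Si](C)(C)C(C)(C)C)C[C@@H](O[Si](C)(C)C(C)(C)C)C[C@H](O[Si](C)(C)C(C)(C)C)C[C@@H](O[Si](C)(C)C(C)(C)C)C[C@H](O)C[C@@H](O)[C@@H](C)[C@H](O[Si](C)(C)C(C)(C)C)/C(C)=C\C[C@H](O[Si](C)(C)C(C)(C)C)CCC[C@H](O[Si](C)(C)C(C)(C)C)CCC[C@H](O[Si](C)(C)C(C)(C)C)CCCCCCC#CC | intermediate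
50 | C3–C38 ethyl Z-enoate with TBSO at C7, C9, C11, C13, C15, C17, C19, C23, C27, C31 | CCOC(=O)/C(C)=C\C[C@H](O[Si](C)(C)C(C)(C)C)C[C@@H](O[Si](C)(C)C(C)(C)C)C[C@H](O[Si](C)(C)C(C)(C)C)C[C@@H](O[Si](C)(C)C(C)(C)C)C[C@H](O[Si](C)(C)C(C)(C)C)C[C@@H](O[Si](C)(C)C(C)(C)C)[C@@H](C)[C@H](O[Si](C)(C)C(C)(C)C)/C(C)=C\C[C@H](O[Si](C)(C)C(C)(C)C)CCC[C@H](O[Si](C)(C)C(C)(C)C)CCC[C@H](O[Si](C)(C)C(C)(C)C)CCCCCCC#CC | intermediate
51 | C3–C38 Z-allylic alcohol (ten TBSO groups) | OC/C(C)=C\C[C@H](O[Si](C)(C)C(C)(C)C)C[C@@H](O[Si](C)(C)C(C)(C)C)C[C@H](O[Si](C)(C)C(C)(C)C)C[C@@H](O[Si](C)(C)C(C)(C)C)C[C@H](O[Si](C)(C)C(C)(C)C)C[C@@H](O[Si](C)(C)C(C)(C)C)[C@@H](C)[C@H](O[Si](C)(C)C(C)(C)C)/C(C)=C\C[C@H](O[Si](C)(C)C(C)(C)C)CCC[C@H](O[Si](C)(C)C(C)(C)C)CCC[C@H](O[Si](C)(C)C(C)(C)C)CCCCCCC#CC | intermediate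
52 | C3–C38 Z-enal (ten TBSO groups) | O=C/C(C)=C\C[C@H](O[Si](C)(C)C(C)(C)C)C[C@@H](O[Si](C)(C)C(C)(C)C)C[C@H](O[Si](C)(C)C(C)(C)C)C[C@@H](O[Si](C)(C)C(C)(C)C)C[C@H](O[Si](C)(C)C(C)(C)C)C[C@@H](O[Si](C)(C)C(C)(C)C)[C@@H](C)[C@H](O[Si](C)(C)C(C)(C)C)/C(C)=C\C[C@H](O[Si](C)(C)C(C)(C)C)CCC[C@H](O[Si](C)(C)C(C)(C)C)CCC[C@H](O[Si](C)(C)C(C)(C)C)CCCCCCC#CC | intermediate
53 | seco ester diyne, per-TBS ether (C41 ester of the (2Z,4Z)-dienoic acid; CH3–C≡C at C37 and at C40) | CC#CC[C@@H]([C@@H](C)[C@H](O[Si](C)(C)C(C)(C)C)CCCCC[C@@H](C)O[Si](C)(C)C(C)(C)C)OC(=O)/C=C\C(C)=C/C[C@H](O[Si](C)(C)C(C)(C)C)C[C@@H](O[Si](C)(C)C(C)(C)C)C[C@H](O[Si](C)(C)C(C)(C)C)C[C@@H](O[Si](C)(C)C(C)(C)C)C[C@H](O[Si](C)(C)C(C)(C)C)C[C@@H](O[Si](C)(C)C(C)(C)C)[C@@H](C)[C@H](O[Si](C)(C)C(C)(C)C)/C(C)=C\C[C@H](O[Si](C)(C)C(C)(C)C)CCC[C@H](O[Si](C)(C)C(C)(C)C)CCC[C@H](O[Si](C)(C)C(C)(C)C)CCCCCCC#CC | intermediate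
54 | 42-membered cycloalkyne lactone, per-TBS ether (C38≡C39) | CC1=C/C[C@H](O[Si](C)(C)C(C)(C)C)C[C@@H](O[Si](C)(C)C(C)(C)C)C[C@H](O[Si](C)(C)C(C)(C)C)C[C@@H](O[Si](C)(C)C(C)(C)C)C[C@H](O[Si](C)(C)C(C)(C)C)C[C@@H](O[Si](C)(C)C(C)(C)C)[C@@H](C)[C@H](O[Si](C)(C)C(C)(C)C)/C(C)=C\C[C@H](O[Si](C)(C)C(C)(C)C)CCC[C@H](O[Si](C)(C)C(C)(C)C)CCC[C@H](O[Si](C)(C)C(C)(C)C)CCCCCCC#CC[C@@H]([C@@H](C)[C@H](O[Si](C)(C)C(C)(C)C)CCCCC[C@@H](C)O[Si](C)(C)C(C)(C)C)OC(=O)/C=C\1 | intermediate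
55 | per-TBS macrolactone with Z-C38=C39 | CC1=C/C[C@H](O[Si](C)(C)C(C)(C)C)C[C@@H](O[Si](C)(C)C(C)(C)C)C[C@H](O[Si](C)(C)C(C)(C)C)C[C@@H](O[Si](C)(C)C(C)(C)C)C[C@H](O[Si](C)(C)C(C)(C)C)C[C@@H](O[Si](C)(C)C(C)(C)C)[C@@H](C)[C@H](O[Si](C)(C)C(C)(C)C)/C(C)=C\C[C@H](O[Si](C)(C)C(C)(C)C)CCC[C@H](O[Si](C)(C)C(C)(C)C)CCC[C@H](O[Si](C)(C)C(C)(C)C)CCCCCC/C=C\C[C@@H]([C@@H](C)[C@H](O[Si](C)(C)C(C)(C)C)CCCCC[C@@H](C)O[Si](C)(C)C(C)(C)C)OC(=O)/C=C\1 | intermediate
56 | CNP0392687.2: 42-membered (2Z,4Z,20Z,38Z)-macrolactone with 7S,9R,11S,13R,15S,17R,18R,19S,23R,27R,31R,41S and side chain 42S,43R,49R | CC1=C/C[C@H](O)C[C@@H](O)C[C@H](O)C[C@@H](O)C[C@H](O)C[C@@H](O)[C@@H](C)[C@H](O)/C(C)=C\C[C@H](O)CCC[C@H](O)CCC[C@H](O)CCCCCC/C=C\C[C@@H]([C@@H](C)[C@H](O)CCCCC[C@@H](C)O)OC(=O)/C=C\1 | target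

**Counts and risks**

Total step count: 39 (36 to the precursor, the key step, 2 after it).
Longest linear sequence: 22 steps (steps 8–20, then 31–39, from 1-bromo-5-chloropentane).

Steps most likely to fail:

1. Step 37. Intermolecular alkyne exchange may outrun the intramolecular one, so that acyclic diyne oligomers build up, or the alkylidyne may be consumed before the ring closes. Fallback (ring closed at C2=C3 by olefination instead): the route is left at enal 52 and phosphonate 47. Alkyne cross-metathesis of 52 with an excess of 47 (Mo(≡C-C6H4-4-OMe)(OSiPh3)3, 5 Å molecular sieves, toluene), in which the catalyst is expected to leave the enal untouched, joins C38 to C39 in the open chain and should give the open-chain enal phosphonate F1. An intramolecular Still–Gennari olefination of F1 under high dilution (KN(SiMe3)2, 18-crown-6, THF, −78 → −20 °C, slow addition) then closes the 42-membered ring and comes back to the route at cycloalkyne 54.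

2. Step 31. The α-methyl centre of the enol borinate may give too little facial bias, so that both C15 epimers form, and retro-aldol cleavage or β-elimination may erode the adduct. Fallback (open transition state, control taken from the aldehyde): ketone 33 is converted with TMSOTf and Et3N (CH2Cl2, −78 °C) into the trimethylsilyl enol ether F2. A BF3·OEt2-mediated Mukaiyama aldol addition of F2 to aldehyde 11 at −78 °C is then steered by the β-silyloxy centre C13 of the aldehyde (1,3-anti polar induction) and comes back to the route at aldol adduct 48.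

3. Step 36. The olefination may lose Z-selectivity at C2=C3, or the base may isomerise the enal or the newly formed dienoate. Fallback (ester bond made by acylation): from enal 52, Still–Gennari olefination with methyl 2-[bis(2,2,2-trifluoroethoxy)phosphoryl]acetate gives the methyl (2Z,4Z)-dienoate F3, from which minor geometric isomers are removed. Me3SnOH (1,2-dichloroethane, 70 °C) then frees the (2Z,4Z)-dienoic acid F4, and Shiina esterification with alcohol 45 (2-methyl-6-nitrobenzoic anhydride, DMAP, Et3N, CH2Cl2, rt) comes back to the route at seco ester 53.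

Further compounds
F1 | step 37 | open-chain C3–C50 enal phosphonate (C38≡C39 formed, C3 aldehyde, O41 phosphonoacetate, twelve TBSO groups) | O=C/C(C)=C\C[C@H](O[Si](C)(C)C(C)(C)C)C[C@@H](O[Si](C)(C)C(C)(C)C)C[C@H](O[Si](C)(C)C(C)(C)C)C[C@@H](O[Si](C)(C)C(C)(C)C)C[C@H](O[Si](C)(C)C(C)(C)C)C[C@@H](O[Si](C)(C)C(C)(C)C)[C@@H](C)[C@H](O[Si](C)(C)C(C)(C)C)/C(C)=C\C[C@H](O[Si](C)(C)C(C)(C)C)CCC[C@H](O[Si](C)(C)C(C)(C)C)CCC[C@H](O[Si](C)(C)C(C)(C)C)CCCCCCC#CC[C@@H]([C@@H](C)[C@H](O[Si](C)(C)C(C)(C)C)CCCCC[C@@H](C)O[Si](C)(C)C(C)(C)C)OC(=O)CP(=O)(OCC(F)(F)F)OCC(F)(F)F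
F2 | step 31 | trimethylsilyl enol ether of ketone 33 (2-(trimethylsilyloxy)alk-1-ene, C16=C17) | C=C(O[Si](C)(C)C)[C@@H](C)[C@H](O[Si](C)(C)C(C)(C)C)/C(C)=C\C[C@H](O[Si](C)(C)C(C)(C)C)CCC[C@H](O[Si](C)(C)C(C)(C)C)CCC[C@H](O[Si](C)(C)C(C)(C)C)CCCCCCC#CC
F3 | step 36 | methyl C1–C38 (2Z,4Z)-dienoate (ten TBSO groups) | COC(=O)/C=C\C(C)=C/C[C@H](O[Si](C)(C)C(C)(C)C)C[C@@H](O[Si](C)(C)C(C)(C)C)C[C@H](O[Si](C)(C)C(C)(C)C)C[C@@H](O[Si](C)(C)C(C)(C)C)C[C@H](O[Si](C)(C)C(C)(C)C)C[C@@H](O[Si](C)(C)C(C)(C)C)[C@@H](C)[C@H](O[Si](C)(C)C(C)(C)C)/C(C)=C\C[C@H](O[Si](C)(C)C(C)(C)C)CCC[C@H](O[Si](C)(C)C(C)(C)C)CCC[C@H](O[Si](C)(C)C(C)(C)C)CCCCCCC#CC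
F4 | step 36 | C1–C38 (2Z,4Z)-dienoic acid (ten TBSO groups) | OC(=O)/C=C\C(C)=C/C[C@H](O[Si](C)(C)C(C)(C)C)C[C@@H](O[Si](C)(C)C(C)(C)C)C[C@H](O[Si](C)(C)C(C)(C)C)C[C@@H](O[Si](C)(C)C(C)(C)C)C[C@H](O[Si](C)(C)C(C)(C)C)C[C@@H](O[Si](C)(C)C(C)(C)C)[C@@H](C)[C@H](O[Si](C)(C)C(C)(C)C)/C(C)=C\C[C@H](O[Si](C)(C)C(C)(C)C)CCC[C@H](O[Si](C)(C)C(C)(C)C)CCC[C@H](O[Si](C)(C)C(C)(C)C)CCCCCCC#CC
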